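**Retrosynthetic overview**

- The two sulfate esters (on O4 and on the C7 oxygen) are put on last, onto a diol whose O5 is held as a silyl ether. C7 comes from a benzoate ester, and O5 is introduced at C5, ortho to the O4 phenol, by formylation and Dakin oxidation.
- The strategy rests on the contiguous C2(Br)–C3(Br)–C4(O) edge of the benzene ring, with the C7 carbon on C1 para to O4 and hydrogen on C6. This pattern is the imprint of a 2-silyloxycyclohexa-1,3-diene carrying both bromines, joined to a propiolate.
- The benzene ring (the only ring) is therefore disconnected at C1–C2 and C5–C6: an Alder–Rickert sequence of [4+2] addition of methyl propiolate to 3,4-dibromo-2-silyloxycyclohexa-1,3-diene, then loss of ethene.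
- The diene comes from cyclohexane-1,3-dione by C2 bromination, enol-to-vinyl-bromide exchange and kinetic enol silylation, so no bromination of an arene is needed.

Key step: step 4

Assumption: the target is drawn as the free bis(hydrogen sulfate); the sulfate monoesters 16 and 17 are written in this neutral form, would be handled as disodium salts, and the free acid 17 is released only at the end on a cold acid-form resin.

**Route**

Step 1
Reactants: 1 cyclohexane-1,3-dione
Product: 2 2-bromocyclohexane-1,3-dione (present mainly as its enol)
Conditions: Br2 (1.0 equiv), H2O, 0–5 °C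
Reagents that add atoms: bromine, BrBr
Why: Electrophilic α-bromination of the enolised 1,3-dione occurs at C2, the carbon between the carbonyls, and one equivalent should stop at the monobromide because the brominated enol is less nucleophilic.

Step 2
Reactants: 2 2-bromocyclohexane-1,3-dione
Product: 3 2,3-dibromocyclohex-2-en-1-one
Conditions: (COBr)2 (1.3 equiv), DMF (cat.), CH2Cl2, 0 °C → rt
Reagents that add atoms: oxalyl bromide, O=C(Br)C(=O)Br
Why: Vilsmeier-type activation of the vinylogous acid followed by addition–elimination of bromide is the standard conversion of a cyclic 1,3-dione enol into a β-bromoenone.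

Step 3
Reactants: 3 2,3-dibromocyclohex-2-en-1-one
Product: 5 3,4-dibromo-2-(tert-butyldimethylsilyloxy)cyclohexa-1,3-diene, via lithium dienolate 4 (not isolated)
Conditions: LiN(i-Pr)2 (1.1 equiv), THF, −78 °C; TBSCl (1.2 equiv), DMPU, −78 → 0 °C; cold NaHCO3 work-up
Reagents that add atoms: tert-butyldimethylsilyl chloride, CC(C)(C)[Si](C)(C)Cl
Why: Kinetic α′-deprotonation of the enone at C6 by the hindered amide gives the cross-conjugated dienolate, which is trapped on oxygen (kinetic enol silylation); the non-nucleophilic base should leave the vinylic bromides alone at −78 °C.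

Step 4
Reactants: 5 3,4-dibromo-2-(tert-butyldimethylsilyloxy)cyclohexa-1,3-diene; 6 methyl propiolate
Product: 8 methyl 2,3-dibromo-4-(tert-butyldimethylsilyloxy)benzoate, via bicyclo[2.2.2]octadiene adduct 7 (not isolated)
Conditions: 6 (4 equiv), BHT (cat.), o-xylene, sealed tube, 130 °C then 180 °C
Reagents that add atoms: none
Why: The electron-rich 2-silyloxydiene 5 and the electron-poor alkyne 6 should combine in a concerted, asynchronous [4+2] cycloaddition to the bicyclo[2.2.2]octa-2,5-diene 7, which on further heating undergoes a retro-[4+2] reaction that expels the saturated two-carbon bridge as ethene, aromatisation making the loss irreversible. The closest known reaction type is the Alder–Rickert synthesis of 4-silyloxybenzoates from 2-silyloxycyclohexa-1,3-dienes and acetylenic esters. The six-membered ring that becomes the arene is closed by intermolecular cycloaddition, the C1–C2 and C5–C6 bonds (benzoate numbering) being formed in the same event. No stereocentre persists, since the two bridgehead carbons of 7 arise as a racemic pair and become planar arene carbons. The step needs regioselectivity, which the silyloxy group secures by making the unsubstituted CH terminus of the diene the nucleophilic end that bonds to the β-CH carbon of the propiolate, so that the ester carbon joins the brominated terminus and ends para to O4; the terminal bromine, a weak π-donor, directs in the same sense. The two bromines lower the diene HOMO and crowd one terminus, so a slower reaction than with the parent silyloxydiene is expected, which is why excess alkyne, a radical inhibitor and a sealed vessel are specified.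

Step 5
Reactants: 8 methyl 2,3-dibromo-4-(tert-butyldimethylsilyloxy)benzoate
Product: 9 methyl 2,3-dibromo-4-hydroxybenzoate
Conditions: KHF2 (2 equiv), MeOH, rt
Reagents that add atoms: none
Why: Fluoride cleavage of an aryl silyl ether should be fast here because the phenoxide (para to the ester, ortho to bromine) is a good leaving group; the ester and the C–Br bonds are inert.

Step 6
Reactants: 9 methyl 2,3-dibromo-4-hydroxybenzoate
Product: 11 methyl 2,3-dibromo-5-formyl-4-hydroxybenzoate, via magnesium salicyl alkoxide 10 (not isolated)
Conditions: MgCl2 (anhydrous, 3 equiv), Et3N (4 equiv), (CH2O)n (8 equiv), MeCN, reflux; 1 M HCl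
Reagents that add atoms: formaldehyde (as paraformaldehyde), C=O
Why: In this Casnati–Skattebøl ortho-formylation the magnesium phenoxide delivers formaldehyde to the only free ortho carbon, C5 (C3 carries bromine), and the salicyl alkoxide is oxidised to the aldehyde by hydride transfer to a second formaldehyde.

Step 7
Reactants: 11 methyl 2,3-dibromo-5-formyl-4-hydroxybenzoate
Product: 13 methyl 2,3-dibromo-4,5-dihydroxybenzoate, via aryl formate 12 (not isolated)
Conditions: 30% H2O2 (1.5 equiv), NaOH (2.5 equiv, aq), THF, 0 °C, N2; NaHSO3, then HCl to pH 2
Reagents that add atoms: hydrogen peroxide, OO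
Why: In the Dakin oxidation hydroperoxide adds to the aldehyde, the aryl group activated by the ortho phenoxide migrates to oxygen and the formate is hydrolysed in the flask; the methyl ester, deactivated by the para phenoxide and shielded by the ortho bromine, should survive the short cold exposure to hydroxide.

Step 8
Reactants: 13 methyl 2,3-dibromo-4,5-dihydroxybenzoate
Product: 14 methyl 2,3-dibromo-5-(tert-butyldimethylsilyloxy)-4-hydroxybenzoate
Conditions: NaH (2.1 equiv), THF–DMF, 0 °C; TBSCl (1.0 equiv), 0 °C → rt; aq NH4Cl
Reagents that add atoms: tert-butyldimethylsilyl chloride, CC(C)(C)[Si](C)(C)Cl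
Why: In this silylation of the catechol dianion the O5 oxide (meta to the ester, unhindered) is more basic and nucleophilic than the O4 oxide (para to the ester, flanked by Br on C3), and any O4 silyl ether should shift to O5 by 1,2 O→O silyl migration, so kinetic and thermodynamic control favour the same monosilyl ether.

Step 9
Reactants: 14 methyl 2,3-dibromo-5-(tert-butyldimethylsilyloxy)-4-hydroxybenzoate
Product: 15 [2,3-dibromo-5-(tert-butyldimethylsilyloxy)-4-hydroxyphenyl]methanol
Conditions: i-Bu2AlH (4 equiv), CH2Cl2, −78 → 0 °C; aq potassium sodium tartrate
Reagents that add atoms: none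
Why: Aluminium hydride reduction of the methyl ester to the primary alcohol proceeds after the phenol has been taken up as its aluminium phenoxide; aryl bromides and the aryl silyl ether are inert to the hydride at this temperature.

Step 10
Reactants: 15 [2,3-dibromo-5-(tert-butyldimethylsilyloxy)-4-hydroxyphenyl]methanol
Product: 16 2,3-dibromo-5-(tert-butyldimethylsilyloxy)-4-(sulfooxy)benzyl hydrogen sulfate (handled as the disodium salt)
Conditions: SO3·pyridine (6 equiv), pyridine, 0 °C → rt; aq NaHCO3; reverse-phase chromatography
Reagents that add atoms: sulfur trioxide–pyridine complex, O=S(=O)=O.c1ccncc1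
Why: O-Sulfonation by a sulfur trioxide–amine complex converts the primary benzylic alcohol and the acidic O4 phenol into sulfate monoesters while O5 stays blocked; sulfating O4 together with C7–OH also removes any path to a para-quinone methide.

Step 11
Reactants: 16 2,3-dibromo-5-(tert-butyldimethylsilyloxy)-4-(sulfooxy)benzyl hydrogen sulfate
Product: 17 2,3-dibromo-5-hydroxy-4-(sulfooxy)benzyl hydrogen sulfate (target)
Conditions: KHF2 (2 equiv), MeOH, 0 °C → rt; sulfonic acid cation-exchange resin (H+ form), H2O, 0 °C; kept cold in dilute solution
Reagents that add atoms: none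
Why: Fluoride cleavage of the phenolic silyl ether leaves sulfate monoester anions untouched, and the freed O5 phenol is meta to C1 and so cannot expel the benzylic sulfate; cation exchange then gives the acid form as drawn.

**Compound list**

1 | cyclohexane-1,3-dione | O=C1CCCC(=O)C1 | starting material
2 | 2-bromocyclohexane-1,3-dione | O=C1CCCC(=O)C1Br | intermediate
3 | 2,3-dibromocyclohex-2-en-1-one | O=C1CCCC(Br)=C1Br | intermediate
4 | lithium 5,6-dibromocyclohexa-1,5-dien-1-olate (lithium dienolate, not isolated) | [Li+].[O-]C1=CCCC(Br)=C1Br | intermediate
5 | 3,4-dibromo-2-(tert-butyldimethylsilyloxy)cyclohexa-1,3-diene | CC(C)(C)[Si](C)(C)OC1=CCCC(Br)=C1Br | intermediate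
6 | methyl propiolate | C#CC(=O)OC | starting material
7 | methyl 1,6-dibromo-5-(tert-butyldimethylsilyloxy)bicyclo[2.2.2]octa-2,5-diene-2-carboxylate (racemic, not isolated) | COC(=O)C1=CC2CCC1(Br)C(Br)=C2O[Si](C)(C)C(C)(C)C | intermediate
8 | methyl 2,3-dibromo-4-(tert-butyldimethylsilyloxy)benzoate | COC(=O)c1ccc(O[Si](C)(C)C(C)(C)C)c(Br)c1Br | intermediate
9 | methyl 2,3-dibromo-4-hydroxybenzoate | COC(=O)c1ccc(O)c(Br)c1Br | intermediate
10 | methyl 2,3-dibromo-4-hydroxy-5-(hydroxymethyl)benzoate (as its magnesium salt, not isolated) | COC(=O)c1cc(CO)c(O)c(Br)c1Br | intermediate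
11 | methyl 2,3-dibromo-5-formyl-4-hydroxybenzoate | COC(=O)c1cc(C=O)c(O)c(Br)c1Br | intermediate
12 | methyl 2,3-dibromo-5-(formyloxy)-4-hydroxybenzoate (not isolated) | COC(=O)c1cc(OC=O)c(O)c(Br)c1Br | intermediate
13 | methyl 2,3-dibromo-4,5-dihydroxybenzoate | COC(=O)c1cc(O)c(O)c(Br)c1Br | intermediate
14 | methyl 2,3-dibromo-5-(tert-butyldimethylsilyloxy)-4-hydroxybenzoate | COC(=O)c1cc(O[Si](C)(C)C(C)(C)C)c(O)c(Br)c1Br | intermediate
15 | [2,3-dibromo-5-(tert-butyldimethylsilyloxy)-4-hydroxyphenyl]methanol | OCc1cc(O[Si](C)(C)C(C)(C)C)c(O)c(Br)c1Br | intermediate
16 | 2,3-dibromo-5-(tert-butyldimethylsilyloxy)-4-(sulfooxy)benzyl hydrogen sulfate | O=S(=O)(O)OCc1cc(O[Si](C)(C)C(C)(C)C)c(OS(=O)(=O)O)c(Br)c1Br | intermediate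
17 | 2,3-dibromo-5-hydroxy-4-(sulfooxy)benzyl hydrogen sulfate | O=S(=O)(O)OCc1cc(O)c(OS(=O)(=O)O)c(Br)c1Br | target

**Step count**

Total steps: 11. Longest linear sequence: 11 steps (from cyclohexane-1,3-dione).

**Steps most likely to fail**

Step 4. The cycloaddition may be outrun by thermal oligomerisation of the alkyne and by slow desilylation of the diene, because the two bromines deactivate and crowd the diene. Steric repulsion at the brominated terminus could also erode the regiochemistry. The fallback keeps the six ring carbons of the dione and aromatises them instead of annulating. It sets out from diene 5, which is treated with Pd(OAc)2 (divalent palladium, 1 equiv) in MeCN at rt; this Saegusa–Ito dehydrosilylation gives a 2,5-dienone that should tautomerise at once to 2,3-dibromophenol F1. NIS with catalytic TsOH in MeCN should then iodinate para to the hydroxyl to give 2,3-dibromo-4-iodophenol F2. Methoxycarbonylation of the C–I bond (CO 1 atm, MeOH, Et3N, PdCl2(PPh3)2 cat., 50 °C), in which zerovalent palladium inserts into C–I well before C–Br, should give phenol 9, where the route is rejoined before step 6.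

Step 8. Silylation may occur on both oxygens or the silyl group may scramble between O4 and O5, so that the two catechol oxygens are not cleanly told apart. The fallback uses a group that cannot migrate and carries it to the end. It sets out from catechol 13, whose dianion (NaH 2.1 equiv, DMSO) is alkylated with allyl bromide (1.0 equiv) at the more basic, unhindered O5 oxide to give methyl 5-(allyloxy)-2,3-dibromo-4-hydroxybenzoate F3. Reduction with i-Bu2AlH as in step 9 should give [5-(allyloxy)-2,3-dibromo-4-hydroxyphenyl]methanol F4, and sulfation as in step 10 should give 5-(allyloxy)-2,3-dibromo-4-(sulfooxy)benzyl hydrogen sulfate F5. Deallylation with Pd(PPh3)4 (zerovalent palladium, cat.) and morpholine in THF–MeOH at rt, where π-allyl formation is much faster than insertion into the aryl C–Br bonds, followed by the acid resin, comes back to the route at target 17.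

Step 10. Sulfation of the hindered O4 phenol (between Br on C3 and the silyloxy group) may stay incomplete under conditions mild enough for the benzylic sulfate, and forcing it may solvolyse the benzylic sulfate or strip the silyl ether. The fallback separates the two sulfations. It sets out from ester 14, which is sulfated on O4 alone under forcing conditions (SO3·NMe3, Et3N, DMF, 50 °C) to give methyl 2,3-dibromo-5-(tert-butyldimethylsilyloxy)-4-(sulfooxy)benzoate F6, isolated as its tetrabutylammonium salt. The ester is reduced with i-Bu2AlH in CH2Cl2 (−78 → 0 °C), the sulfate monoester anion being inert to hydride, to give 2,3-dibromo-6-(tert-butyldimethylsilyloxy)-4-(hydroxymethyl)phenyl hydrogen sulfate F7. The unhindered primary alcohol is then sulfated with SO3·pyridine in DMF at 0 °C, which comes back to the route at 16.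

**Further compounds**

F1 | step 4 | 2,3-dibromophenol | Oc1cccc(Br)c1Br
F2 | step 4 | 2,3-dibromo-4-iodophenol | Oc1ccc(I)c(Br)c1Br
F3 | step 8 | methyl 5-(allyloxy)-2,3-dibromo-4-hydroxybenzoate | C=CCOc1cc(C(=O)OC)c(Br)c(Br)c1O
F4 | step 8 | [5-(allyloxy)-2,3-dibromo-4-hydroxyphenyl]methanol | C=CCOc1cc(CO)c(Br)c(Br)c1O
F5 | step 8 | 5-(allyloxy)-2,3-dibromo-4-(sulfooxy)benzyl hydrogen sulfate | C=CCOc1cc(COS(=O)(=O)O)c(Br)c(Br)c1OS(=O)(=O)O
F6 | step 10 | methyl 2,3-dibromo-5-(tert-butyldimethylsilyloxy)-4-(sulfooxy)benzoate | COC(=O)c1cc(O[Si](C)(C)C(C)(C)C)c(OS(=O)(=O)O)c(Br)c1Br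
F7 | step 10 | 2,3-dibromo-6-(tert-butyldimethylsilyloxy)-4-(hydroxymethyl)phenyl hydrogen sulfate | OCc1cc(O[Si](C)(C)C(C)(C)C)c(OS(=O)(=O)O)c(Br)c1Br
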